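**Plan**

1. The target is read as (1R,2R,5S,6S)-2,6-bis(3,4-dimethoxyphenyl)-3,7-dioxabicyclo[3.3.0]octan-1-ol. Ring A (C1, C2, O3, C4, C5) and ring B (C5, C6, O7, C8, C1) are cis-fused, with the OH on C1 and the H on C5 on the convex face and both aryl groups on the concave face.
2. Enabling feature: C2 and C6 are each a benzylic carbon bonded to a ring oxygen (O3, O7) and a bridgehead (C1, C5), and the core is C2-symmetric apart from the C1 hydroxyl. Both can therefore be carried as the carbonyl carbons of one six-carbon hydroxy bislactone.
3. Retrosynthesis: cut C2–H and C6–H (ionic hydrogenation of a bis-hemiketal), then Ar–C2 and Ar–C6 (aryllithium on the bislactone), then O7–C6 of lactone B together with C1–O and C8–O (dihydroxylation), then C1=C8 (α-methylenation of paraconic acid).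
4. Forward: ring A is bought as the lactone of (S)-paraconic acid, C8 is added as an exocyclic methylene, osmylation and lactonisation close ring B, both aryl groups are joined in one operation, and a double deoxygenation ends the route.
5. Stereochemistry: C5 is bought. C1 follows from osmylation anti to the C5 carboxyl, since only that diol can close the cis-fused lactone B. C2 and C6 are set together by hydride delivery to the convex face of the bicycle.

Key step: step 4

Assumption: (S)-paraconic acid is taken as a purchasable building block; where only the racemate is stocked, salt resolution with 1-phenylethylamine is the usual access.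

**Route**

Step 1
Reactants: 1 (S)-paraconic acid, (3S)-5-oxooxolane-3-carboxylic acid
Product: 3 (3S)-4-methylidene-5-oxooxolane-3-carboxylic acid, via carboxylated lactone 2 (not isolated)
Conditions: MeOMgOCO2Me (2 M in DMF), 130 °C; then 37% aq. HCHO, PhNHMe, NaOAc, AcOH, rt; aq. HCl work-up
Reagents that add atoms: formaldehyde, C=O
Why: Stiles carboxylation of the lactone α-CH2 (held as a magnesium chelate) followed by decarboxylative Mannich methylenation is the standard way to α-methylene paraconic acids; the only stereocentre (the future C5) is α to a carboxylate, is not deprotonated and should be carried through unchanged.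

Step 2
Reactants: 3 (3S)-4-methylidene-5-oxooxolane-3-carboxylic acid
Product: 5 (1R,5R)-1-hydroxy-3,7-dioxabicyclo[3.3.0]octane-2,6-dione, via diol acid 4 (not isolated)
Conditions: OsO4 (cat.), NMO, acetone/H2O, 0 °C to rt; then 2 M aq. HCl, rt
Reagents that add atoms: N-methylmorpholine N-oxide, C[N+]1([O-])CCOCC1; water, O
Why: Upjohn dihydroxylation in which OsO4 should add to the exocyclic C1=C8 bond anti to the carboxyl group on C5, so that the new C1–OH is trans and the CH2OH (C8) cis to that carboxyl, after which acid closes lactone B by 5-exo-trig acyl substitution, a closure open only to this diol (cis-fused bicycle), so the minor diol stays an acid and is washed out.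

Step 3
Reactants: 5 (1R,5R)-1-hydroxy-3,7-dioxabicyclo[3.3.0]octane-2,6-dione
Product: 6 (1R,5R)-1-(trimethylsilyloxy)-3,7-dioxabicyclo[3.3.0]octane-2,6-dione
Conditions: TMSCl, imidazole, CH2Cl2, 0 °C to rt
Reagents that add atoms: chlorotrimethylsilane, C[Si](C)(C)Cl
Why: Standard silyl ether formation caps the tertiary C1 hydroxyl, so that no alkoxide sits β to the C6 carbonyl during the aryllithium addition and the bislactone dissolves in THF at low temperature; no stereocentre is touched.

Step 4
Reactants: 6 (1R,5R)-1-(trimethylsilyloxy)-3,7-dioxabicyclo[3.3.0]octane-2,6-dione; 7 4-bromo-1,2-dimethoxybenzene (2.4 equiv)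
Product: 10 (1R,5R)-2,6-bis(3,4-dimethoxyphenyl)-3,7-dioxabicyclo[3.3.0]octane-1,2,6-triol, via aryllithium 8 (not isolated), via silylated bis-hemiketal 9 (not isolated)
Conditions: 7, n-BuLi, THF, −78 °C; then 6, −78 to −50 °C; then 1 M aq. HCl, THF, 0 °C
Reagents that add atoms: none
Why: Bromine–lithium exchange turns 7 into aryllithium 8, which adds once to each lactone carbonyl of 6 (C2 in ring A, C6 in ring B) to give the dilithium salt of 9; five-membered lithium hemiketal alkoxides should not collapse to ketones at −78 °C, so each carbonyl takes up one aryl group and both aryl–carbon bonds (Ar–C2 and Ar–C6) form in one operation. The closest known reaction type is the addition of aryllithiums to silyl-protected aldonolactones in C-aryl glycoside synthesis and to furofuranone lactones in lignan synthesis. No ring is closed: rings A and B of the bislactone are kept as cyclic hemiketals. The two new stereocentres (hemiketal carbons C2 and C6) are not controlled and need not be, because both are flattened to oxocarbenium ions in step 5, where the cis-fused bicycle fixed by C1 and C5 decides their configuration. The step needs 1,2-addition to win over deprotonation at C5–H (which would expel the ring A carboxylate by β-elimination) and over double addition; the low temperature, the non-enolisable α-quaternary C2 carbonyl and the silyl cap on O1 (no alkoxide next to either carbonyl) should secure this. Dilute acid on quench removes the TMS group and leaves 10 as a mixture of hemiketal epimers, to be used crude.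

Step 5
Reactants: 10 (1R,5R)-2,6-bis(3,4-dimethoxyphenyl)-3,7-dioxabicyclo[3.3.0]octane-1,2,6-triol
Product: 11 (1R,2R,5S,6S)-2,6-bis(3,4-dimethoxyphenyl)-3,7-dioxabicyclo[3.3.0]octan-1-ol
Conditions: Et3SiH, BF3·OEt2, CH2Cl2/MeCN, −40 to −10 °C; sat. aq. NaHCO3 quench
Reagents that add atoms: none
Why: Ionic hydrogenation of aryl hemiketals (as in C-aryl glycoside and furofuran lignan synthesis): BF3 ionises each hemiketal to an aryl-stabilised oxocarbenium ion and Et3SiH should deliver hydride to the convex face of the cis-fused bicycle (cis to C1–OH at C2, cis to C5–H at C6), which leaves both aryl groups on the concave face, i.e. (2R,6S), while the free tertiary alcohol is tolerated.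

**Compound list**

1 | (S)-paraconic acid, (3S)-5-oxooxolane-3-carboxylic acid | O=C1OC[C@@H](C(=O)O)C1 | starting material
2 | (4S)-2-oxooxolane-3,4-dicarboxylic acid, magnesium chelate in the flask, C3 undefined (not isolated) | O=C1OC[C@@H](C(=O)O)C1C(=O)O | intermediate
3 | (3S)-4-methylidene-5-oxooxolane-3-carboxylic acid | O=C1OC[C@@H](C(=O)O)C1=C | intermediate
4 | (3R,4R)-4-hydroxy-4-(hydroxymethyl)-5-oxooxolane-3-carboxylic acid (not isolated) | O=C1OC[C@@H](C(=O)O)[C@@]1(O)CO | intermediate
5 | (1R,5R)-1-hydroxy-3,7-dioxabicyclo[3.3.0]octane-2,6-dione | O=C1OC[C@@]2(O)C(=O)OC[C@@H]12 | intermediate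
6 | (1R,5R)-1-(trimethylsilyloxy)-3,7-dioxabicyclo[3.3.0]octane-2,6-dione | O=C1OC[C@@]2(O[Si](C)(C)C)C(=O)OC[C@@H]12 | intermediate
7 | 4-bromo-1,2-dimethoxybenzene | COc1ccc(Br)cc1OC | starting material
8 | 3,4-dimethoxyphenyllithium (not isolated) | COc1ccc([Li])cc1OC | intermediate
9 | (1R,5R)-2,6-bis(3,4-dimethoxyphenyl)-1-(trimethylsilyloxy)-3,7-dioxabicyclo[3.3.0]octane-2,6-diol, dilithium alkoxide until the quench, C2 and C6 undefined (not isolated) | COc1ccc(C2(O)OC[C@@]3(O[Si](C)(C)C)C(O)(c4ccc(OC)c(OC)c4)OC[C@@H]23)cc1OC | intermediate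
10 | (1R,5R)-2,6-bis(3,4-dimethoxyphenyl)-3,7-dioxabicyclo[3.3.0]octane-1,2,6-triol, hemiketal epimers at C2 and C6 | COc1ccc(C2(O)OC[C@@]3(O)C(O)(c4ccc(OC)c(OC)c4)OC[C@@H]23)cc1OC | intermediate
11 | (1R,2R,5S,6S)-2,6-bis(3,4-dimethoxyphenyl)-3,7-dioxabicyclo[3.3.0]octan-1-ol | COc1ccc([C@H]2OC[C@@]3(O)[C@@H](c4ccc(OC)c(OC)c4)OC[C@@H]23)cc1OC | target

**Step count and risks**

Total step count: 5. Longest linear sequence: 5 steps (from 1; compound 7 enters in step 4).

The three steps most likely to fail:

Step 4. The aryllithium may deprotonate C5–H, and the enolate would then open ring A by β-elimination. A lithium hemiketal may collapse to the ketone and take up a second aryl group. The hindered C2 carbonyl may react incompletely. Fallback, from 5 back to 10: both lactones are opened with Me(MeO)NH·HCl and AlMe3 in CH2Cl2 to give (2R,3R)-2-hydroxy-2,3-bis(hydroxymethyl)-N,N'-dimethoxy-N,N'-dimethylbutanediamide F1. Its three hydroxyls are capped with TMSCl and imidazole to give the tris(trimethylsilyl) ether F2. Aryllithium 8 (from 7 and n-BuLi, THF, −78 °C) then adds to both Weinreb amides, whose N-methoxy chelates stop each addition at the ketone stage, to give the bis(aryl ketone) tris(trimethylsilyl) ether F3. Treatment with 1 M HCl in THF removes the silyl groups, and the keto triol should close to bis-hemiketal 10.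

Step 5. Hydride may be delivered to the C2 oxocarbenium ion from the concave face, because the convex face at C2 carries the neighbouring C1 oxygen. The Lewis acid may also epimerise the electron-rich benzylic ether centres through ring-opened benzylic cations. Fallback, from 5 back to 11: the C1 hydroxyl is silylated with i-Pr2SiHCl and imidazole instead of TMSCl, giving the (diisopropylsilyl) ether of the bislactone F4. Double addition of 8 with an aq. NH4Cl quench gives the silyl-tethered bis-hemiketal F5. With BF3·OEt2 and Et3SiH in CH2Cl2 at −78 °C, the Si–H on O1 should pass hydride to C2 within a five-membered transition state on the O1 face, modelled on the Lewis-acid-promoted intramolecular hydrosilylation of hydroxy ketones through hydridosilyl ethers, while Et3SiH reduces C6 from the convex face; this gives the 1-O-(fluorodiisopropylsilyl) ether of the target F6. TBAF in THF then frees 11.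

Step 2. Osmylation may show poor facial selectivity, since the carboxylate on C5 is only a medium-sized shield. The basic medium may also shift the exocyclic double bond into the ring. Fallback, from 3 back to 5: the acid is esterified under base-free conditions (tert-butyl 2,2,2-trichloroacetimidate, cat. BF3·OEt2) to tert-butyl (3S)-4-methylidene-5-oxooxolane-3-carboxylate F7, whose bulky ester should shield one face more strongly. OsO4/NMO then gives tert-butyl (3R,4R)-4-hydroxy-4-(hydroxymethyl)-5-oxooxolane-3-carboxylate F8. TFA in CH2Cl2 cleaves the ester and closes lactone B to give 5.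

**Further compounds**

F1 | step 4 | (2R,3R)-2-hydroxy-2,3-bis(hydroxymethyl)-N,N'-dimethoxy-N,N'-dimethylbutanediamide | CON(C)C(=O)[C@](O)(CO)[C@@H](CO)C(=O)N(C)OC
F2 | step 4 | (2R,3R)-N,N'-dimethoxy-N,N'-dimethyl-2-(trimethylsilyloxy)-2,3-bis(trimethylsilyloxymethyl)butanediamide | CON(C)C(=O)[C@](O[Si](C)(C)C)(CO[Si](C)(C)C)[C@@H](CO[Si](C)(C)C)C(=O)N(C)OC
F3 | step 4 | (2R,3R)-1,4-bis(3,4-dimethoxyphenyl)-2-(trimethylsilyloxy)-2,3-bis(trimethylsilyloxymethyl)butane-1,4-dione | COc1ccc(C(=O)[C@](O[Si](C)(C)C)(CO[Si](C)(C)C)[C@@H](CO[Si](C)(C)C)C(=O)c2ccc(OC)c(OC)c2)cc1OC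
F4 | step 5 | (1R,5R)-1-(diisopropylsilyloxy)-3,7-dioxabicyclo[3.3.0]octane-2,6-dione | O=C1OC[C@@]2(O[SiH](C(C)C)C(C)C)C(=O)OC[C@@H]12
F5 | step 5 | (1R,5R)-2,6-bis(3,4-dimethoxyphenyl)-1-(diisopropylsilyloxy)-3,7-dioxabicyclo[3.3.0]octane-2,6-diol | COc1ccc(C2(O)OC[C@@]3(O[SiH](C(C)C)C(C)C)C(O)(c4ccc(OC)c(OC)c4)OC[C@@H]23)cc1OC
F6 | step 5 | (1R,2R,5S,6S)-2,6-bis(3,4-dimethoxyphenyl)-1-(fluorodiisopropylsilyloxy)-3,7-dioxabicyclo[3.3.0]octane | COc1ccc([C@H]2OC[C@@]3(O[Si](F)(C(C)C)C(C)C)[C@@H](c4ccc(OC)c(OC)c4)OC[C@@H]23)cc1OC
F7 | step 2 | tert-butyl (3S)-4-methylidene-5-oxooxolane-3-carboxylate | O=C1OC[C@@H](C(=O)OC(C)(C)C)C1=C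
F8 | step 2 | tert-butyl (3R,4R)-4-hydroxy-4-(hydroxymethyl)-5-oxooxolane-3-carboxylate | O=C1OC[C@@H](C(=O)OC(C)(C)C)[C@@]1(O)CO
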